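**Plan**
- The retrosynthesis first cuts the C4–Br and C6–Br bonds of ring A (electrophilic bromination), then C5–Br (Sandmeyer, back to a nitro group).
- Ring A is then cut at C4–C5 and C5–C6. C5 lies between C4 and C6 and para to the C2 hydroxyl, so C5 maps onto nitromethane, and C1(OMe)–C2(OH)–C3(OAr) with C4 and C6 map onto a 3-aryloxy-5-methoxy-4-pyranone whose carbonyl becomes C2–OH.
- The pyranone is cut at both O–CH and both CH=C bonds to 1-(2,4-dibromophenoxy)-3-methoxypropan-2-one and two formyl equivalents. The ketone comes from 2,4-dibromophenol and glycidyl methyl ether, cut at the alkyl C–O bond of the aryl ether.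
- Forward: ring B is bought; the chain is joined by epoxide opening; the pyranone ring closes in step 4; ring A closes in step 5; the bromines follow in steps 7 and 8.
- Stereochemistry: the target has no stereocentre; the racemic carbinol centre made in step 1 is oxidised away in step 2.

Key step: step 5

Remark: racemic glycidyl methyl ether is used. The double-bond geometries written for 6 and 9 are the expected ones; they are mobile under the reaction conditions and do not affect the outcome.

**Step 1**
Reactants: 1 2,4-dibromophenol; 2 glycidyl methyl ether (racemic)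
Product: 3 (±)-1-(2,4-dibromophenoxy)-3-methoxypropan-2-ol
Conditions: K2CO3 (0.2 equiv), DMF, 90 °C
Reagents that add atoms: none
Why: Base-catalysed SN2 opening of the epoxide by the aryloxide at the unsubstituted CH2 (phenol–epoxide addition) should give the secondary alcohol, whose racemic carbinol centre is removed in step 2.

**Step 2**
Reactants: 3 (±)-1-(2,4-dibromophenoxy)-3-methoxypropan-2-ol
Product: 4 1-(2,4-dibromophenoxy)-3-methoxypropan-2-one
Conditions: Dess–Martin periodinane (1.2 equiv), CH2Cl2, rt
Reagents that add atoms: none
Why: Dess–Martin oxidation of a secondary alcohol to the ketone runs under neutral conditions that leave the aryl bromides and both ethers untouched.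

**Step 3**
Reactants: 4 1-(2,4-dibromophenoxy)-3-methoxypropan-2-one; 5 N,N-dimethylformamide dimethyl acetal (two equivalents are consumed)
Product: 6 (1Z,4Z)-2-(2,4-dibromophenoxy)-1,5-bis(dimethylamino)-4-methoxypenta-1,4-dien-3-one
Conditions: neat 5 (5 equiv), 110 °C, MeOH distilled off
Reagents that add atoms: N,N-dimethylformamide dimethyl acetal, COC(OC)N(C)C (the second equivalent of 5, which supplies the second CH–NMe2 unit)
Why: Both α-methylenes are activated by the carbonyl and an adjacent oxygen, so each should condense with one molecule of the amide acetal (double enaminone formation), removal of methanol driving the second condensation.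

**Step 4**
Reactants: 6 (1Z,4Z)-2-(2,4-dibromophenoxy)-1,5-bis(dimethylamino)-4-methoxypenta-1,4-dien-3-one
Product: 7 3-(2,4-dibromophenoxy)-5-methoxy-4H-pyran-4-one
Conditions: 2 M aq. HCl, THF, 50 °C
Reagents that add atoms: water, O
Why: Acid hydrolysis of one vinylogous amide to the hydroxymethylene ketone, addition of its enol oxygen to the other protonated enaminone terminus and loss of the second dimethylamine should give the 4-pyranone (cyclocondensation of a bis-enaminone, the usual route to 3,5-disubstituted 4-pyranones).

**Step 5**
Reactants: 7 3-(2,4-dibromophenoxy)-5-methoxy-4H-pyran-4-one; 8 nitromethane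
Product: 10 2-(2,4-dibromophenoxy)-6-methoxy-4-nitrophenol, via ring-opened nitro dienolate 9 (not isolated)
Conditions: 8 (5 equiv), KOtBu (3 equiv), tBuOH, 80 °C; then 1 M HCl
Reagents that add atoms: none
Why: Potassium methanenitronate, K[CH2NO2], adds in conjugate fashion to C2 (or the equivalent C6) of the vinylogous ester 7, and the resulting enolate expels the ring oxygen by E1cB to give the acyclic formyl enolate 9 with a CH2NO2 terminus. The re-formed nitronate carbon then attacks the aldehyde carbon in an intramolecular Henry addition that closes ring A in the 6-exo-trig mode, and loss of water with tautomerisation gives the 4-nitrophenolate, protonated on work-up. The closest known reaction type is the ring transformation of pyrylium salts into nitrobenzenes and of 4-pyranones into 4-nitrophenols with nitromethane and base, an opening and reclosure related to the conversion of 3-alkoxy-4-pyranones into pyridinones by amines. No stereocentre is formed. The step needs attack at C2 or C6 and not at the C4 carbonyl; both positions are unsubstituted CH and lead to the same product, whereas the cross-conjugated carbonyl is flanked by the aryloxy and methoxy groups, addition there is reversible, and the irreversible aromatisation drains the mixture to 10. The aryl bromides and the diaryl ether carry no activating group for nucleophilic substitution and should survive the alkoxide.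

**Step 6**
Reactants: 10 2-(2,4-dibromophenoxy)-6-methoxy-4-nitrophenol
Product: 11 4-amino-2-(2,4-dibromophenoxy)-6-methoxyphenol
Conditions: Fe powder (5 equiv), AcOH/EtOH, 70 °C, argon; used at once
Reagents that add atoms: none
Why: Béchamp-type reduction of the nitro group by iron in acetic acid is selective over aryl bromides and aryl ethers, and the air-sensitive aminophenol is carried on without storage.

**Step 7**
Reactants: 11 4-amino-2-(2,4-dibromophenoxy)-6-methoxyphenol
Product: 13 4-bromo-2-(2,4-dibromophenoxy)-6-methoxyphenol, via diazonium bromide 12 (not isolated)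
Conditions: NaNO2 (1.05 equiv), 48% aq. HBr/AcOH, 0 °C; then CuBr (0.3 equiv), 48% aq. HBr, 0 to 60 °C
Reagents that add atoms: hydrogen bromide, Br (bromine of 13 and counter-ion of 12); sodium nitrite, [Na+].[O-]N=O (terminal nitrogen of 12 only)
Why: Diazotisation in strong acid keeps the aminophenol protonated and the diazonium in its phenol form, and the CuBr-catalysed Sandmeyer bromo-dediazoniation (electron transfer from CuBr gives the aryl radical, which takes bromine from the CuBr2 so formed) puts bromine on the carbon that came from nitromethane.

**Step 8**
Reactants: 13 4-bromo-2-(2,4-dibromophenoxy)-6-methoxyphenol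
Product: 14 3,4,5-tribromo-2-(2,4-dibromophenoxy)-6-methoxyphenol (CNP0152859.0)
Conditions: Br2 (2.2 equiv), AcOH, rt
Reagents that add atoms: bromine, BrBr
Why: The two open positions of ring A are each ortho to one ether oxygen and para to the other (resorcinol-type cooperative activation), so electrophilic aromatic bromination should fill both while ring B, with one ether oxygen and two bromines, reacts far more slowly.

**Compound list**
1 | 2,4-dibromophenol | Oc1ccc(Br)cc1Br | starting material
2 | glycidyl methyl ether, 2-(methoxymethyl)oxirane, racemic | COCC1CO1 | starting material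
3 | (±)-1-(2,4-dibromophenoxy)-3-methoxypropan-2-ol | COCC(O)COc1ccc(Br)cc1Br | intermediate
4 | 1-(2,4-dibromophenoxy)-3-methoxypropan-2-one | COCC(=O)COc1ccc(Br)cc1Br | intermediate
5 | N,N-dimethylformamide dimethyl acetal | COC(OC)N(C)C | starting material
6 | (1Z,4Z)-2-(2,4-dibromophenoxy)-1,5-bis(dimethylamino)-4-methoxypenta-1,4-dien-3-one | CN(C)/C=C(\OC)C(=O)/C(Oc1ccc(Br)cc1Br)=C/N(C)C | intermediate
7 | 3-(2,4-dibromophenoxy)-5-methoxy-4H-pyran-4-one | COc1cocc(Oc2ccc(Br)cc2Br)c1=O | intermediate
8 | nitromethane | C[N+](=O)[O-] | starting material
9 | potassium (1E,4E)-4-(2,4-dibromophenoxy)-2-methoxy-6-nitro-3-oxohexa-1,4-dien-1-olate (ring-opened nitro dienolate, not isolated) | [K+].[O-]/C=C(/OC)C(=O)/C(Oc1ccc(Br)cc1Br)=C\C[N+](=O)[O-] | intermediate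
10 | 2-(2,4-dibromophenoxy)-6-methoxy-4-nitrophenol | COc1cc([N+](=O)[O-])cc(Oc2ccc(Br)cc2Br)c1O | intermediate
11 | 4-amino-2-(2,4-dibromophenoxy)-6-methoxyphenol | COc1cc(N)cc(Oc2ccc(Br)cc2Br)c1O | intermediate
12 | 3-(2,4-dibromophenoxy)-4-hydroxy-5-methoxybenzenediazonium bromide (not isolated) | COc1cc([N+]#N)cc(Oc2ccc(Br)cc2Br)c1O.[Br-] | intermediate
13 | 4-bromo-2-(2,4-dibromophenoxy)-6-methoxyphenol | COc1cc(Br)cc(Oc2ccc(Br)cc2Br)c1O | intermediate
14 | 3,4,5-tribromo-2-(2,4-dibromophenoxy)-6-methoxyphenol | COc1c(O)c(Oc2ccc(Br)cc2Br)c(Br)c(Br)c1Br | target

**Total step count:** 8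
**Longest linear sequence:** 8 steps (1 and 2 to 14)

**Steps most likely to fail**

Step 5. The conjugate addition of the nitronate may be slow because the C3 and C5 oxygen substituents make C2 and C6 less electrophilic. The ring-opened formyl enolate may also be lost by retro-Claisen deformylation before it recloses. The fallback sets out from ketone 4 and builds ring A by a different bond set. Condensation of 4 with sodium nitromalonaldehyde monohydrate, NaC3H2NO4·H2O, in aqueous ethanolic NaOH at rt is a double aldol condensation with aromatisation, the classical route from 1,3-disubstituted acetones to 2,6-disubstituted 4-nitrophenols. It comes back to the route at 10 and makes no compound outside the list (F0).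

Step 7. Nitrous acid may oxidise the electron-rich aminophenol to quinonoid material. The diazonium phenol may also collapse to a quinone diazide that resists bromide transfer, or couple to azo dyes. The fallback sets out from 10 and masks the phenol before the nitrogen chemistry. Acetylation (Ac2O, pyridine) should give 2-(2,4-dibromophenoxy)-6-methoxy-4-nitrophenyl acetate F1, and Fe in AcOH should then give 4-amino-2-(2,4-dibromophenoxy)-6-methoxyphenyl acetate F2. The amino group now directs NBS (2 equiv, MeCN, 0 °C) to its two ortho positions, the only open positions of ring A, to give 4-amino-3,5-dibromo-2-(2,4-dibromophenoxy)-6-methoxyphenyl acetate F3. Non-aqueous diazotisation and bromination (tBuONO, CuBr2, MeCN, 60 °C) should pass through 4-acetoxy-2,6-dibromo-3-(2,4-dibromophenoxy)-5-methoxybenzenediazonium bromide F4 to 3,4,5-tribromo-2-(2,4-dibromophenoxy)-6-methoxyphenyl acetate F5. Methanolysis (K2CO3, MeOH, rt) brings the sequence back to the route at 14. This path also avoids brominating a free phenol in step 8.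

Step 3. The second condensation may stall at the mono-enaminone, because the first vinylogous amide lowers the acidity of the remaining methylene, and long heating may degrade the material. The fallback sets out from 4. Double Claisen formylation (ethyl formate, NaH, THF, 0 °C to rt, then acidification) should give (1E,4E)-2-(2,4-dibromophenoxy)-1,5-dihydroxy-4-methoxypenta-1,4-dien-3-one F6, drawn as the chelated bis-enol of the dialdehyde. Acid cyclodehydration (p-TsOH, toluene, reflux with water removal) then closes the pyranone and comes back to the route at 7.

**Further compounds**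
F0 | step 5 | none | none
F1 | step 7 | 2-(2,4-dibromophenoxy)-6-methoxy-4-nitrophenyl acetate | COc1cc([N+](=O)[O-])cc(Oc2ccc(Br)cc2Br)c1OC(C)=O
F2 | step 7 | 4-amino-2-(2,4-dibromophenoxy)-6-methoxyphenyl acetate | COc1cc(N)cc(Oc2ccc(Br)cc2Br)c1OC(C)=O
F3 | step 7 | 4-amino-3,5-dibromo-2-(2,4-dibromophenoxy)-6-methoxyphenyl acetate | COc1c(Br)c(N)c(Br)c(Oc2ccc(Br)cc2Br)c1OC(C)=O
F4 | step 7 | 4-acetoxy-2,6-dibromo-3-(2,4-dibromophenoxy)-5-methoxybenzenediazonium bromide | COc1c(Br)c([N+]#N)c(Br)c(Oc2ccc(Br)cc2Br)c1OC(C)=O.[Br-]
F5 | step 7 | 3,4,5-tribromo-2-(2,4-dibromophenoxy)-6-methoxyphenyl acetate | COc1c(Br)c(Br)c(Br)c(Oc2ccc(Br)cc2Br)c1OC(C)=O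
F6 | step 3 | (1E,4E)-2-(2,4-dibromophenoxy)-1,5-dihydroxy-4-methoxypenta-1,4-dien-3-one | O/C=C(/OC)C(=O)/C(Oc1ccc(Br)cc1Br)=C\O
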